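Numbering used throughout (cembrane locants): C1–C14 form the carbocycle (C1 = lactone β‑carbon, C2 = ketone, C4=C5 olefin with Me‑18 on C4, Me‑19 on C8, C9 and C12 = ether carbons, Me‑20 on C12, C13 = carbinol, C14 = lactone O‑carbon); C15 (bearing Me‑17) and C16 are the lactone α‑carbon and carbonyl. In these terms the target 26 is (1R,4E,8R,9R,12R,13R,14S,15R).

## The problem

Target 26 is a cembranolide: a 14‑membered carbocycle (C1–C14) spanned by a 2,5‑trans oxolane (O between C9 and C12), fused cis at C1/C14 to an α‑methyl‑γ‑lactone (ring O–C14–C1–C15–C16) and carrying a C2 ketone that is β,γ to the 4E trisubstituted olefin. Seven stereocentres fall into two blocks: C8/C9, and the contiguous pentad C12–C13–C14–C1–C15, with C9 and C12 related 1,4 across the ether oxygen. C8/C9 have no neighbour to lean on and need reagent control. C12/C13 can be set from olefin geometry through an epoxide opened by O9; the C13 oxygen can then steer C14 (chelation), C14 can steer C1 (cyclic transition state) and C1 can steer C15 (thermodynamic trans). The ketone makes C1–H acidic, which invites epimerisation at C1, β‑elimination of the C14 acyloxy group and migration of C4=C5 into conjugation; a free C2 hydroxyl next to the lactone can take over the acyl group. The ketone must therefore appear last and under neutral conditions. The hardest task is closing a 14‑membered carbocycle across a trans‑bridged oxolane while fixing C1 and C14. The feature that makes the key step possible is the lactone ring O–C14–C1–C15–C16: the carboxyl C16 and the one‑carbon branch C17 hang on C15, C15 hangs on C1, and the ring oxygen sits on C14 next to the C13 carbinol. This is the retron of the addition of a 2‑(alkoxycarbonyl)allyl metal (C17–C15(C16)=C1) to a C14 aldehyde with a neighbouring oxygen at C13. C1–C14 is also the bond that the terpene cyclase presumably closes, with the same polarity (C14 electrophile, C1=C15 π‑nucleophile, olefin left at C15=C17).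

## Retrosynthesis

End game, no C–C bond cut: 26 is the C13 PMB ether 25 after oxidative deprotection, 25 comes from the C2 carbinol 24 by oxidation, 24 from its triethylsilyl ether 23, and the C15 methyl stereocentre of 23 from the α‑methylene lactone 21 by conjugate reduction and equilibration. This order keeps C1 non‑enolisable until the last two steps and leaves C15 as the only acidic centre when it is equilibrated.

Key disconnection, 21 to 18: the C1–C14 bond and the lactone C16–O bond are cut together, which opens both the carbocycle and the lactone and removes the C1 and C14 stereocentres. Cutting C4=C5 instead (metathesis) would give no control of olefin geometry and set no stereocentre. Cutting C2–C3 (acyl‑anion alkylation) needs a strong base next to a lactone. Cutting C5–C6 (sp2–sp3 coupling) is feasible but sets nothing. The precursor 18 is an open chain with one ring and four permanent stereocentres; the product 21 has the complete tricyclic skeleton and six of the seven. The forward reaction must be an intramolecular Barbier allylation that is γ‑selective, chelation‑controlled at C14 and syn‑selective at C1, followed by lactonisation.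

18 to 8 and 15: bromo aldehyde 18 comes from alcohol 17 and this from the allylic alcohol 16 (no C–C change). 16 is cut at C5–C6 into the oxolane fragment 8 (terminal vinyl group) and the vinyl iodide 15. This bond joins an sp3 to an sp2 carbon away from all stereocentres, and the vinyl iodide fixes the 4E geometry before coupling. The two halves are of similar size (five steps each).

8 to 1: 8 comes from the diol 6 through the arylidene acetal 7 (differentiation of the C13 and C14 oxygens). In 6 the C12–O bond of the oxolane is cut, which leads to the epoxy alcohol 5 and the (Z)‑allylic alcohol 4; the forward step is asymmetric epoxidation and 5‑exo opening by O9 with inversion at C12. 4 is cut at C8–C9 (syn crotylation) to aldehyde 2, and 2 arises by cleaving the distal olefin of neryl acetate 1. The cheap terpene thus supplies C9–C14 with Me‑20 and the Z olefin that encodes the C12/C13 relationship.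

15 to 9: the C1–C15 bond of 15 is cut (Morita–Baylis–Hillman) to aldehyde 13 and methyl acrylate 14. 13 comes from the bis‑silyl ether 12 and the diol 11, whose (E)‑vinyl iodide is made from the alkyne of 10 by carbometalation. 10 is (S)‑glycidol 9 opened by a two‑carbon alkynyl nucleophile.

## Roads not taken

Alternative 1: the most obvious cut is C4=C5, closed by ring‑closing metathesis of the diene A1 (lactone and oxolane already in place) with the second‑generation Grubbs catalyst RuCl2(=CHPh)(PCy3)(H2IMes) to give 23. The precursor A1 must already hold all seven stereocentres, so the ring closure solves nothing but the ring. It has to form a trisubstituted olefin from a 1,1‑disubstituted partner, and the E/Z outcome in a 14‑membered ring is not under control. The chosen plan fixes the olefin geometry in an acyclic vinyl iodide and lets the ring closure create C1 and C14.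

Alternative 2: a transannular, biosynthesis‑like ether formation, in which the macrocyclic epoxy alcohol A2 (C9 hydroxyl, 12,13‑epoxide, lactone and ketone present) is cyclised by acid to 26 in the last step. The epoxide would protect the C13 oxygen to the end. However, reaching A2 requires the carbocycle to be closed with the epoxide in place of the C13 oxygen handle, so C14 is no longer steered by chelation, and the acid‑labile tertiary epoxide must survive the whole end game beside the β,γ‑unsaturated ketone. The chosen plan runs the same epoxide opening early, on an acyclic substrate where 5‑exo attack has no competitor, and uses the liberated C13 oxygen to control C14.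

Alternative 3: the classical cembranoid closure at C2–C3, intramolecular alkylation of the protected cyanohydrin anion of A3 by its allylic bromide, then unmasking to 25. The strong amide base needed cannot be used beside the lactone (C15–H is comparably acidic), the final cyanohydrin cleavage is basic and the product is a β‑acyloxy ketone prone to elimination. The closure also sets no stereocentre, so C1, C14 and C15 would have to be built beforehand in acyclic form.

Key step: step 14

Remark: the C2 carbinol centre (R, from 9) and the C1 carbinol centre of 15 and 16 (both epimers) are destroyed in steps 17 and 12 and do not reach the target. Where a descriptor changes without a bond to the stereocentre being made or broken (9 to 10, 17 to 18), only the priority order changes.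

## Steps

Step 1
Reactants: 1 neryl acetate
Product: 2 (2Z)-3-methyl-6-oxohex-2-en-1-yl acetate
Conditions: O3 (1 equiv), CH2Cl2, pyridine (cat.), −78 °C; Me2S, −78 → 23 °C
Reagents that add atoms: ozone, [O-][O+]=O
Why: Ozonolysis with reductive work-up; the allylic acetate lowers the electron density of the C12=C13 olefin, so one equivalent of ozone should cleave the isopropylidene olefin first; no stereocentre is formed.

Step 2
Reactants: 2 (2Z)-3-methyl-6-oxohex-2-en-1-yl acetate
Product: 4 (2Z,6R,7R)-3,7-dimethylnona-2,8-diene-1,6-diol, via hydroxy acetate 3 (not isolated)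
Conditions: cis-2-butene, n-BuLi, KOt-Bu, THF, −78 → −45 °C; (−)-Ipc2BOMe [from (+)-α-pinene], −78 °C; BF3·OEt2; 2, −78 °C; then 3 M NaOH, 30% H2O2, 23 °C → reflux
Reagents that add atoms: cis-2-butene, C/C=C\C
Why: Brown crotylboration through a chair transition state: the (Z)-crotyl group gives the syn C8-methyl/C9-hydroxyl pair and the isopinocampheyl groups direct attack to the Si face of the aldehyde, which should set 8R,9R; the basic peroxide work-up oxidises the boron residues and saponifies the allylic acetate of 3.

Step 3
Reactants: 4 (2Z,6R,7R)-3,7-dimethylnona-2,8-diene-1,6-diol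
Product: 6 (1R)-1-[(2R,5R)-5-[(2R)-but-3-en-2-yl]-2-methyloxolan-2-yl]ethane-1,2-diol, via epoxy alcohol 5 (not isolated)
Conditions: Ti(OiPr)4 (20 mol %), D-(−)-diisopropyl tartrate (24 mol %), t-BuOOH, 4 Å MS, CH2Cl2, −20 °C; then CSA (10 mol %), 0 °C
Reagents that add atoms: tert-butyl hydroperoxide, CC(C)(C)OO
Why: Sharpless asymmetric epoxidation under reagent control (D-tartrate on a (Z)-allylic alcohol gives the (12S,13R)-epoxide 5), then acid-promoted 5-exo opening by the C9 hydroxyl at the tertiary C12 with inversion, which sets C12 (R), keeps C13 (R) and gives the 2,5-trans ring; ring-size preference and cation stability both favour attack at C12.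

Step 4
Reactants: 6 (1R)-1-[(2R,5R)-5-[(2R)-but-3-en-2-yl]-2-methyloxolan-2-yl]ethane-1,2-diol
Product: 7 (4R)-4-[(2R,5R)-5-[(2R)-but-3-en-2-yl]-2-methyloxolan-2-yl]-2-(4-methoxyphenyl)-1,3-dioxolane (both acetal epimers)
Conditions: 4-MeOC6H4CH(OMe)2, PPTS (cat.), CH2Cl2, 23 °C
Reagents that add atoms: 4-methoxybenzaldehyde dimethyl acetal, COc1ccc(cc1)C(OC)OC
Why: Acid-catalysed transacetalisation of the 1,2-diol; the acetal carbon is reduced in step 5, so its configuration does not matter.

Step 5
Reactants: 7 arylidene acetal
Product: 8 (2R)-2-[(2R,5R)-5-[(2R)-but-3-en-2-yl]-2-methyloxolan-2-yl]-2-[(4-methoxyphenyl)methoxy]ethan-1-ol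
Conditions: i-Bu2AlH, CH2Cl2, −78 → 0 °C; Rochelle salt work-up
Reagents that add atoms: none
Why: Regioselective reductive opening of the arylidene acetal: the aluminium reagent binds the less hindered primary oxygen and hydride is delivered to the oxocarbenium ion, which should leave the PMB group on the hindered C13 oxygen and the C14 primary alcohol free.

Step 6
Reactants: 9 (S)-glycidol
Product: 10 (2R)-pent-4-yne-1,2-diol
Conditions: LiC≡CH·H2NCH2CH2NH2, DMSO, 0 → 23 °C
Reagents that add atoms: lithium acetylide ethylenediamine complex, [Li]C#C.NCCN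
Why: SN2 opening of the terminal epoxide carbon by the acetylide; the stereocentre is not touched.

Step 7
Reactants: 10 (2R)-pent-4-yne-1,2-diol
Product: 11 (2R,4E)-5-iodo-4-methylpent-4-ene-1,2-diol
Conditions: AlMe3, Cp2ZrCl2 (25 mol %), CH2Cl2, 0 → 23 °C; then I2, THF, −30 → 0 °C
Reagents that add atoms: trimethylaluminium, C[Al](C)C; iodine, II
Why: Zirconium-catalysed carboalumination (Negishi) adds methyl and aluminium syn across the terminal alkyne with methyl on the internal carbon; iodinolysis with retention gives the (E)-vinyl iodide that carries C4, C5 and Me-18.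

Step 8
Reactants: 11 (2R,4E)-5-iodo-4-methylpent-4-ene-1,2-diol
Product: 12 (2R,4E)-5-iodo-4-methyl-1,2-bis(triethylsilyloxy)pent-4-ene
Conditions: Et3SiCl, imidazole, DMF, 0 → 23 °C
Reagents that add atoms: chlorotriethylsilane, CC[Si](Cl)(CC)CC
Why: Standard silylation of both hydroxyls.

Step 9
Reactants: 12 (2R,4E)-5-iodo-4-methyl-1,2-bis(triethylsilyloxy)pent-4-ene
Product: 13 (2R,4E)-5-iodo-4-methyl-2-(triethylsilyloxy)pent-4-enal
Conditions: (COCl)2, DMSO, CH2Cl2, −78 → −30 °C; Et3N, −78 → 0 °C
Reagents that add atoms: none
Why: Swern conditions convert a primary triethylsilyl ether directly into the aldehyde (the chlorosulfonium salt activates the ether oxygen, Et3SiCl leaves, the ylide fragments), while the secondary silyl ether is untouched.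

Step 10
Reactants: 13 (2R,4E)-5-iodo-4-methyl-2-(triethylsilyloxy)pent-4-enal; 14 methyl acrylate
Product: 15 methyl (4R,6E)-3-hydroxy-7-iodo-6-methyl-2-methylidene-4-(triethylsilyloxy)hept-6-enoate (both C3 epimers)
Conditions: DABCO, methyl acrylate (excess), MeOH (cat.), 23 °C
Reagents that add atoms: none
Why: Morita–Baylis–Hillman reaction; the α-silyloxy aldehyde is an activated electrophile; the new carbinol centre (C1 of the target) forms as a mixture that converges in step 12.

Step 11
Reactants: 8 oxolane alcohol with terminal vinyl group; 15 vinyl iodide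
Product: 16 methyl (4R,6E,10R)-3-hydroxy-10-[(2R,5R)-5-[(1R)-2-hydroxy-1-[(4-methoxyphenyl)methoxy]ethyl]-5-methyloxolan-2-yl]-6-methyl-2-methylidene-4-(triethylsilyloxy)undec-6-enoate (both C3 epimers)
Conditions: 8, 9-BBN, THF, 23 °C; H2O; then 15, Pd(dppf)Cl2 (5 mol %), AsPh3, Cs2CO3, DMF/THF/H2O, 23 °C
Reagents that add atoms: none
Why: B-alkyl Suzuki–Miyaura coupling: anti-Markovnikov hydroboration of the only alkene of 8 and coupling with retention of the vinyl iodide geometry forms C5–C6 and fixes the 4E olefin; acrylate, free hydroxyls, silyl ether and PMB ether should tolerate the mild aqueous base.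

Step 12
Reactants: 16 coupled allylic alcohol
Product: 17 methyl (2Z,4R,6E,10R)-2-(bromomethyl)-10-[(2R,5R)-5-[(1R)-2-hydroxy-1-[(4-methoxyphenyl)methoxy]ethyl]-5-methyloxolan-2-yl]-6-methyl-4-(triethylsilyloxy)undeca-2,6-dienoate
Conditions: NBS, Me2S, CH2Cl2, −20 → 0 °C
Reagents that add atoms: N-bromosuccinimide, O=C1CCC(=O)N1Br
Why: Corey–Kim-type bromination: the sulfonium reagent activates the allylic hydroxyl and bromide attacks the methylene terminus (SN2'), giving the thermodynamically preferred (Z)-2-(bromomethyl)enoate from both C1 epimers; the saturated C14 primary hydroxyl only forms an alkoxysulfonium salt that reverts on work-up.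

Step 13
Reactants: 17 bromo alcohol
Product: 18 methyl (2Z,4R,6E,10R)-2-(bromomethyl)-10-[(2R,5R)-5-[(1S)-1-[(4-methoxyphenyl)methoxy]-2-oxoethyl]-5-methyloxolan-2-yl]-6-methyl-4-(triethylsilyloxy)undeca-2,6-dienoate
Conditions: Dess–Martin periodinane, NaHCO3, CH2Cl2, 0 → 23 °C
Reagents that add atoms: none
Why: Dess–Martin oxidation under buffered, non-basic conditions should give the α-alkoxy aldehyde without epimerisation at C13 and leave the allylic bromide intact.

Step 14
Reactants: 18 bromo aldehyde
Product: 21 macrocyclic α-methylene lactone (15,17-didehydro-2-deoxo-2-(triethylsilyloxy)-13-O-(4-methoxybenzyl) derivative of 26; C1 C8 C9 C12 C13 C14 as in 26), via allylindium species 19 (not isolated), via hydroxy ester 20 (not isolated)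
Conditions: In powder, THF/H2O (3:1), 23 °C, 18 added by syringe pump (final 2 mM); then PPTS (cat.), benzene, 50 °C
Reagents that add atoms: none
Why: Indium inserts into the allylic C17–Br bond and the allylindium species 19 adds to the C14 aldehyde through its γ-carbon C1 (SE2') in a six-membered chair transition state, forming the C1–C14 bond that the presumed biosynthesis also closes with C14 as electrophile and the C1=C15 π-bond as nucleophile, and leaving the C15=C17 methylidene. The closest known reaction type is the Barbier-type (indium or zinc) addition of 2-(bromomethyl)acrylates to aldehydes giving α-methylene-γ-butyrolactones, including its intramolecular use to close medium and large carbocycles, together with chelation-controlled indium allylation of α-oxygenated aldehydes in water. The 14-membered carbocycle closes by 14-exo-trig addition to the aldehyde under high dilution, and the lactone then closes by 5-exo-trig acyl substitution of the C14 hydroxyl of 20 on the methyl ester. C14 is controlled by C13: the metal is held between the aldehyde oxygen and the C13 ether oxygen (the ring oxygen on C12 can assist), and attack on the face away from the quaternary C12 gives the 13,14-syn arrangement (14S). C1 is controlled by the (Z) geometry of the allyl unit: in the chair the C2-bearing substituent is axial, which gives the 1,14-syn adduct and hence the cis-fused lactone (1R). The step needs γ- over α-attack (secured by the cyclic mechanism and by the 14- versus 16-membered alternative), intra- over intermolecular reaction (slow addition at millimolar concentration, with the trans-oxolane and the E-olefin limiting the free rotors), and chelate over Felkin-type face selection (ether oxygen on C13, protic medium). The syn hydroxy ester 20 has hydroxyl and ester cis-disposed and should lactonise on mild acid catalysis, which also makes the addition irreversible.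

Step 15
Reactants: 21 macrocyclic α-methylene lactone
Product: 23 α-methyl lactone (2-deoxo-2-(triethylsilyloxy)-13-O-(4-methoxybenzyl) derivative of 26; 15R), via C15 epimer 22 (not isolated)
Conditions: Li[HB(s-Bu)3], THF, −78 °C; then t-BuOH, −78 → 23 °C
Reagents that add atoms: none
Why: Conjugate hydride addition to the α-methylene lactone gives the lactone enolate; kinetic protonation from the open face should give mainly the all-cis epimer 22, and alkoxide-mediated equilibration of the only acidic centre (C15; C1 is not enolisable while C2 is a silyl ether) should move the methyl group trans to the C1 substituent (15R).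

Step 16
Reactants: 23 α-methyl lactone silyl ether
Product: 24 C2 alcohol (2-deoxo-2-hydroxy-13-O-(4-methoxybenzyl) derivative of 26)
Conditions: HF·pyridine, pyridine, THF, 0 °C
Reagents that add atoms: none
Why: Buffered fluoride cleavage of the secondary triethylsilyl ether; PMB ether and lactone are inert, and the near-neutral medium should keep the freed C2 hydroxyl from attacking the lactone carbonyl (acyl migration).

Step 17
Reactants: 24 C2 alcohol
Product: 25 13-O-(4-methoxybenzyl) ether of 26
Conditions: Dess–Martin periodinane, NaHCO3, CH2Cl2, 0 °C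
Reagents that add atoms: none
Why: Dess–Martin oxidation of the homoallylic alcohol under buffered conditions should give the β,γ-unsaturated ketone without migration of C4=C5 into conjugation, epimerisation at C1 or β-elimination of the C14 acyloxy group.

Step 18
Reactants: 25 PMB ether of the target
Product: 26 target, (1R,4E,8R,9R,12R,13R,14S,15R)-9,12-epoxy-13-hydroxy-2-oxocembr-4-en-16,14-olide
Conditions: DDQ, CH2Cl2/pH 7 phosphate buffer (10:1), 0 °C
Reagents that add atoms: none
Why: Oxidative cleavage of the PMB ether by electron transfer to DDQ and hydrolysis of the resulting oxocarbenium ion; neutral buffered conditions should spare the β,γ-unsaturated ketone, the trisubstituted olefin and the lactone.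

## Compound list

1 | neryl acetate, (2Z)-3,7-dimethylocta-2,6-dien-1-yl acetate | CC(C)=CCC/C(C)=C\COC(C)=O | starting material
2 | (2Z)-3-methyl-6-oxohex-2-en-1-yl acetate | O=CCC/C(C)=C\COC(C)=O | intermediate
3 | (2Z,6R,7R)-6-hydroxy-3,7-dimethylnona-2,8-dien-1-yl acetate | C=C[C@@H](C)[C@H](O)CC/C(C)=C\COC(C)=O | intermediate (not isolated)
4 | (2Z,6R,7R)-3,7-dimethylnona-2,8-diene-1,6-diol | C=C[C@@H](C)[C@H](O)CC/C(C)=C\CO | intermediate
5 | [(2R,3S)-3-[(3R,4R)-3-hydroxy-4-methylhex-5-en-1-yl]-3-methyloxiran-2-yl]methanol | C=C[C@@H](C)[C@H](O)CC[C@]1(C)O[C@@H]1CO | intermediate (not isolated)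
6 | (1R)-1-[(2R,5R)-5-[(2R)-but-3-en-2-yl]-2-methyloxolan-2-yl]ethane-1,2-diol | C=C[C@@H](C)[C@H]1CC[C@@](C)(O1)[C@H](O)CO | intermediate
7 | (4R)-4-[(2R,5R)-5-[(2R)-but-3-en-2-yl]-2-methyloxolan-2-yl]-2-(4-methoxyphenyl)-1,3-dioxolane, both acetal epimers | C=C[C@@H](C)[C@H]1CC[C@@](C)(O1)[C@H]1COC(O1)c1ccc(OC)cc1 | intermediate
8 | (2R)-2-[(2R,5R)-5-[(2R)-but-3-en-2-yl]-2-methyloxolan-2-yl]-2-[(4-methoxyphenyl)methoxy]ethan-1-ol | C=C[C@@H](C)[C@H]1CC[C@@](C)(O1)[C@H](OCc1ccc(OC)cc1)CO | intermediate
9 | (S)-glycidol, [(2S)-oxiran-2-yl]methanol | OC[C@H]1CO1 | starting material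
10 | (2R)-pent-4-yne-1,2-diol | OC[C@H](O)CC#C | intermediate
11 | (2R,4E)-5-iodo-4-methylpent-4-ene-1,2-diol | OC[C@H](O)C/C(C)=C/I | intermediate
12 | (2R,4E)-5-iodo-4-methyl-1,2-bis(triethylsilyloxy)pent-4-ene | CC[Si](CC)(CC)OC[C@H](O[Si](CC)(CC)CC)C/C(C)=C/I | intermediate
13 | (2R,4E)-5-iodo-4-methyl-2-(triethylsilyloxy)pent-4-enal | O=C[C@H](O[Si](CC)(CC)CC)C/C(C)=C/I | intermediate
14 | methyl acrylate | C=CC(=O)OC | starting material
15 | methyl (4R,6E)-3-hydroxy-7-iodo-6-methyl-2-methylidene-4-(triethylsilyloxy)hept-6-enoate, both C3 epimers | COC(=O)C(=C)C(O)[C@H](O[Si](CC)(CC)CC)C/C(C)=C/I | intermediate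
16 | methyl (4R,6E,10R)-3-hydroxy-10-[(2R,5R)-5-[(1R)-2-hydroxy-1-[(4-methoxyphenyl)methoxy]ethyl]-5-methyloxolan-2-yl]-6-methyl-2-methylidene-4-(triethylsilyloxy)undec-6-enoate, both C3 epimers | COC(=O)C(=C)C(O)[C@H](O[Si](CC)(CC)CC)C/C(C)=C/CC[C@@H](C)[C@H]1CC[C@@](C)(O1)[C@H](OCc1ccc(OC)cc1)CO | intermediate
17 | methyl (2Z,4R,6E,10R)-2-(bromomethyl)-10-[(2R,5R)-5-[(1R)-2-hydroxy-1-[(4-methoxyphenyl)methoxy]ethyl]-5-methyloxolan-2-yl]-6-methyl-4-(triethylsilyloxy)undeca-2,6-dienoate | COC(=O)/C(CBr)=C/[C@H](O[Si](CC)(CC)CC)C/C(C)=C/CC[C@@H](C)[C@H]1CC[C@@](C)(O1)[C@H](OCc1ccc(OC)cc1)CO | intermediate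
18 | methyl (2Z,4R,6E,10R)-2-(bromomethyl)-10-[(2R,5R)-5-[(1S)-1-[(4-methoxyphenyl)methoxy]-2-oxoethyl]-5-methyloxolan-2-yl]-6-methyl-4-(triethylsilyloxy)undeca-2,6-dienoate | COC(=O)/C(CBr)=C/[C@H](O[Si](CC)(CC)CC)C/C(C)=C/CC[C@@H](C)[C@H]1CC[C@@](C)(O1)[C@H](OCc1ccc(OC)cc1)C=O | intermediate
19 | allylindium species from 18, formulated as the C17 dibromoindium compound | COC(=O)/C(C[In](Br)Br)=C/[C@H](O[Si](CC)(CC)CC)C/C(C)=C/CC[C@@H](C)[C@H]1CC[C@@](C)(O1)[C@H](OCc1ccc(OC)cc1)C=O | intermediate (not isolated)
20 | macrocyclic hydroxy ester (C1–C14 bond closed, C14 hydroxyl free, methyl 2-substituted acrylate on C1) | C/C1=C\CC[C@@H](C)[C@H]2CC[C@@](C)(O2)[C@H](OCc3ccc(OC)cc3)[C@@H](O)[C@@H](C(=C)C(=O)OC)[C@H](O[Si](CC)(CC)CC)C1 | intermediate (not isolated)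
21 | macrocyclic α-methylene lactone: 15,17-didehydro-2-deoxo-2-(triethylsilyloxy)-13-O-(4-methoxybenzyl) derivative of 26 | C/C1=C\CC[C@@H](C)[C@H]2CC[C@@](C)(O2)[C@H](OCc3ccc(OC)cc3)[C@H]2OC(=O)C(=C)[C@H]2[C@H](O[Si](CC)(CC)CC)C1 | intermediate
22 | C15 epimer of 23 (methyl cis to the C1 substituent) | C/C1=C\CC[C@@H](C)[C@H]2CC[C@@](C)(O2)[C@H](OCc3ccc(OC)cc3)[C@H]2OC(=O)[C@@H](C)[C@H]2[C@H](O[Si](CC)(CC)CC)C1 | intermediate (not isolated)
23 | 2-deoxo-2-(triethylsilyloxy)-13-O-(4-methoxybenzyl) derivative of 26 | C/C1=C\CC[C@@H](C)[C@H]2CC[C@@](C)(O2)[C@H](OCc3ccc(OC)cc3)[C@H]2OC(=O)[C@H](C)[C@H]2[C@H](O[Si](CC)(CC)CC)C1 | intermediate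
24 | 2-deoxo-2-hydroxy-13-O-(4-methoxybenzyl) derivative of 26 | C/C1=C\CC[C@@H](C)[C@H]2CC[C@@](C)(O2)[C@H](OCc3ccc(OC)cc3)[C@H]2OC(=O)[C@H](C)[C@H]2[C@H](O)C1 | intermediate
25 | 13-O-(4-methoxybenzyl) ether of 26 | C/C1=C\CC[C@@H](C)[C@H]2CC[C@@](C)(O2)[C@H](OCc3ccc(OC)cc3)[C@H]2OC(=O)[C@H](C)[C@H]2C(=O)C1 | intermediate
26 | (1R,4E,8R,9R,12R,13R,14S,15R)-9,12-epoxy-13-hydroxy-2-oxocembr-4-en-16,14-olide (CNP0386136.3) | C/C1=C\CC[C@@H](C)[C@H]2CC[C@@](C)(O2)[C@H](O)[C@H]2OC(=O)[C@H](C)[C@H]2C(=O)C1 | target

## Step count and risks

Total step count: 18. Longest linear sequence: 13 (steps 1–5 or 6–10, then 11–18).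

Step 14 (key step). Three processes may defeat it: intermolecular allylation leading to oligomers, erosion of face selectivity at C14 (an ether oxygen holds indium less firmly than a free hydroxyl, so Felkin-type addition may compete with the chelate), and attack through the α-terminus to give a 16-membered ring. The fallback makes the allylation intermolecular and moves the ring closure to C5–C6. It sets out from 8 and 15. Oxidation of 8 with Dess–Martin periodinane gives the aldehyde F1, and bromination of 15 with NBS/Me2S gives the (Z)-allylic bromide F2. Their indium-mediated coupling in aqueous THF, where the aldehyde can be used in excess and the chair transition state is free of ring constraints, gives after lactonisation the α-methylene lactone F3, which carries the terminal vinyl group and the vinyl iodide. Hydroboration of the vinyl group with 9-BBN and intramolecular B-alkyl Suzuki coupling (Pd(dppf)Cl2, AsPh3, Cs2CO3, high dilution) closes the carbocycle and returns to the route at 21.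

Step 15. The equilibration may stall at a mixture of 22 and 23, or the kinetic protonation may dominate if the alkoxide is too weak to re-enolise the lactone. The fallback replaces thermodynamic control by hydroxyl-directed hydrogen delivery. It sets out from 21: buffered HF·pyridine removes the silyl group to give the homoallylic alcohol F4, and hydrogenation with [Ir(cod)(PCy3)(py)]PF6 under H2 in CH2Cl2 lets the C2 hydroxyl, which sits on the same face as the ring substituents of the lactone, guide hydrogen to that face of C15=C17. This places the methyl group trans to C2 and returns to the route at 24. The 1,1-disubstituted olefin should react well before the trisubstituted C4=C5 olefin.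

Step 3. The (Z)-trisubstituted allylic alcohol may be epoxidised with lower face selectivity than an (E) substrate, the polyol product may bind the titanium catalyst and slow turnover, and the epoxide may open before epoxidation is complete. The fallback uses substrate instead of reagent control. It sets out from 3, isolated by working up step 2 without base. VO(acac)2 and t-BuOOH epoxidise the C12=C13 olefin under direction of the C9 hydroxyl (the allylic oxygen is blocked as the acetate), and acetic acid completes the 5-exo opening to the oxolane acetate F5, expected as the 2,5-trans isomer. K2CO3 in methanol removes the acetate and returns to the route at 6.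

Step 1. Over-oxidation, i.e. cleavage of the allylic acetate olefin once the first olefin is consumed, would lower the yield of 2. The fallback separates the two events: it sets out from 1, mCPBA (1 equiv, 0 °C) epoxidises the more electron-rich distal olefin to give the epoxide F6, and H5IO6 in aqueous THF cleaves the epoxide to the aldehyde, returning to the route at 2.

## Further compounds

F1 | step 14 | (2S)-2-[(2R,5R)-5-[(2R)-but-3-en-2-yl]-2-methyloxolan-2-yl]-2-[(4-methoxyphenyl)methoxy]acetaldehyde | C=C[C@@H](C)[C@H]1CC[C@@](C)(O1)[C@H](OCc1ccc(OC)cc1)C=O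
F2 | step 14 | methyl (2Z,4R,6E)-2-(bromomethyl)-7-iodo-6-methyl-4-(triethylsilyloxy)hepta-2,6-dienoate | COC(=O)/C(CBr)=C/[C@H](O[Si](CC)(CC)CC)C/C(C)=C/I
F3 | step 14 | cis-β,γ-disubstituted α-methylene-γ-butyrolactone carrying the oxolane with terminal vinyl group on C14 and the (E)-vinyl iodide chain with C2 OTES on C1 | C=C[C@@H](C)[C@H]1CC[C@@](C)(O1)[C@H](OCc1ccc(OC)cc1)[C@H]1OC(=O)C(=C)[C@H]1[C@H](O[Si](CC)(CC)CC)C/C(C)=C/I
F4 | step 15 | 15,17-didehydro-2-deoxo-2-hydroxy-13-O-(4-methoxybenzyl) derivative of 26 | C/C1=C\CC[C@@H](C)[C@H]2CC[C@@](C)(O2)[C@H](OCc3ccc(OC)cc3)[C@H]2OC(=O)C(=C)[C@H]2[C@H](O)C1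
F5 | step 3 | (2R)-2-[(2R,5R)-5-[(2R)-but-3-en-2-yl]-2-methyloxolan-2-yl]-2-hydroxyethyl acetate | C=C[C@@H](C)[C@H]1CC[C@@](C)(O1)[C@H](O)COC(C)=O
F6 | step 1 | (2Z)-5-(3,3-dimethyloxiran-2-yl)-3-methylpent-2-en-1-yl acetate (racemic epoxide) | CC1(C)OC1CC/C(C)=C\COC(C)=O
A1 | alternative 1 | metathesis diene: α-methyl lactone with C2 OTES and C13 OPMB, C4 as isopropenyl terminus and C5 as vinyl terminus | C=CCC[C@@H](C)[C@H]1CC[C@@](C)(O1)[C@H](OCc1ccc(OC)cc1)[C@H]1OC(=O)[C@H](C)[C@H]1[C@H](O[Si](CC)(CC)CC)CC(C)=C
A2 | alternative 2 | macrocyclic 9-hydroxy-12,13-epoxide (lactone and C2 ketone in place, no ether bridge) | C/C1=C\CC[C@@H](C)[C@H](O)CC[C@]2(C)O[C@@H]2[C@H]2OC(=O)[C@H](C)[C@H]2C(=O)C1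
A3 | alternative 3 | C3 allylic bromide with C2 as 1-ethoxyethyl-protected cyanohydrin on the preformed lactone (C13 OPMB) | BrC/C(C)=C/CC[C@@H](C)[C@H]1CC[C@@](C)(O1)[C@H](OCc1ccc(OC)cc1)[C@H]1OC(=O)[C@H](C)[C@H]1C(C#N)OC(C)OCC
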